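**Strategy.** The oxirane carbon bonded to the arene bears two CH2–O arms: the ring CH2 and the tigloyloxymethyl CH2. Tied together through one oxygen, they become the enantiotopic C2/C4 of an achiral 3-aryl-3-silyloxyoxetane, available by adding the aryllithium to oxetan-3-one. The key step is a chiral hydrogen-bond-donor-catalysed bromide opening of this oxetane. One strain-releasing C–O cleavage turns the two arms into CH2Br (future oxirane CH2) and CH2O (future ester carbon). It thereby sets the only stereocentre, the fully substituted benzylic carbon, by enantiotopic-group selection instead of alkene face selection. Base then relays the bromohydrin to the epoxide; the two different C5 esters go on last.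

Key step: step 4

Assumptions: (i) 4-methoxy-3-methylphenol, oxetan-3-one, tigloyl chloride and angelic anhydride are taken as commercial. (ii) The sense of induction of the squaramide catalyst on this substrate can be assigned by analogy only, so the catalyst enantiomer that opens the pro-S CH2 is the one used (both antipodes are accessible).

**Step 1**
Reactants: 1 4-methoxy-3-methylphenol
Product: 2 2-bromo-4-methoxy-5-methylphenol
Conditions: NBS (1.0 equiv), i-Pr2NH (cat.), CH2Cl2, 0 °C
Reagents that add atoms: N-bromosuccinimide, O=C1CCC(=O)N1Br
Why: Electrophilic aromatic bromination in which the free OH directs ortho (para is blocked by OMe) and the open site para to the methyl group should be preferred over the position flanked by OH and CH3.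

**Step 2**
Reactants: 2 2-bromo-4-methoxy-5-methylphenol
Product: 3 1-(allyloxy)-2-bromo-4-methoxy-5-methylbenzene
Conditions: allyl bromide, K2CO3, acetone, reflux
Reagents that add atoms: allyl bromide, C=CCBr
Why: Williamson ether synthesis; the allyl ether should survive an aryllithium at −78 °C and TMSBr at −78 °C and can later be removed under neutral Pd(0) conditions that spare epoxide and enoate.

**Step 3**
Reactants: 3 1-(allyloxy)-2-bromo-4-methoxy-5-methylbenzene, 4 oxetan-3-one
Product: 7 3-[2-(allyloxy)-5-methoxy-4-methylphenyl]-3-(trimethylsilyloxy)oxetane (achiral), via aryllithium 5 (not isolated), via lithium oxetan-3-olate 6 (not isolated)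
Conditions: n-BuLi, THF, −78 °C; then 4, −78 °C; then TMSCl, −78 °C to rt
Reagents that add atoms: chlorotrimethylsilane, C[Si](C)(C)Cl
Why: Bromine–lithium exchange at −78 °C (faster than anionic cyclisation onto the allyl ether), 1,2-addition of the aryllithium to the strained, poorly enolisable ketone and O-silylation of the alkoxide, so that no free OH remains to release HBr from TMSBr in step 4.

**Step 4**
Reactants: 7 3-[2-(allyloxy)-5-methoxy-4-methylphenyl]-3-(trimethylsilyloxy)oxetane
Product: 9 (S)-3-bromo-2-[2-(allyloxy)-5-methoxy-4-methylphenyl]-1,2-bis(trimethylsilyloxy)propane, via O-silyloxetanium bromide ion pair 8 (not isolated)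
Conditions: TMSBr (1.2 equiv), chiral arylpyrrolidine-derived squaramide hydrogen-bond-donor catalyst (10 mol%), t-BuOMe, −78 °C; Et3N quench, used crude
Reagents that add atoms: bromotrimethylsilane, C[Si](C)(C)Br
Why: The squaramide binds the bromide of TMSBr and so promotes O-silylation of the oxetane to ion pair 8, in which the catalyst-bound bromide attacks one of the two enantiotopic CH2 carbons by SN2 with release of the oxetane strain. The closest known reaction type is the hydrogen-bond-donor (anion-binding) catalysed enantioselective addition of TMSBr to 3-substituted and 3,3-disubstituted oxetanes, with the chiral phosphoric acid-catalysed oxetane desymmetrisations as relatives. No ring is closed: the oxetane is opened, its ring oxygen stays on the CH2 that will carry the tiglate, and the former ketone oxygen stays on the carbinol carbon as the future oxirane oxygen. The new stereocentre is not a reacting atom; its (S) configuration follows only from bromide entering the pro-S CH2, which is under catalyst control (the aryl and OSiMe3 groups at C3 differ strongly in size and π-character and fix the orientation of the oxetanium in the chiral pocket), and the catalyst enantiomer is chosen accordingly. The step needs enantiotopic-group selectivity, and SN2 opening at CH2 in preference to ionisation of the benzylic C3–O bond or participation of the ortho ether oxygen. The second is secured by −78 °C in an ether solvent, by the strain of an sp2 carbon in a four-membered ring next to an oxonium centre, by the poor nucleophilicity of an aryl ether oxygen beside a catalyst-delivered bromide, and by the silyl cap on the tertiary oxygen, which leaves no OH to release HBr for an uncatalysed background opening.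

**Step 5**
Reactants: 9 (S)-3-bromo-2-[2-(allyloxy)-5-methoxy-4-methylphenyl]-1,2-bis(trimethylsilyloxy)propane
Product: 11 {(2S)-2-[2-(allyloxy)-5-methoxy-4-methylphenyl]oxiran-2-yl}methanol, via bromo diol 10 (not isolated)
Conditions: K2CO3, MeOH, 0 °C to rt
Reagents that add atoms: none
Why: Base-mediated methanolysis of both TMS ethers, then intramolecular Williamson etherification (3-exo-tet) of the tertiary alkoxide onto the β-hydrogen-free CH2Br, which is far faster than 4-exo-tet return to the oxetane; the stereocentre is not a reacting atom and the Payne isomer of this 2-aryl glycidol is the same compound in the same configuration, so no erosion is expected.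

**Step 6**
Reactants: 11 {(2S)-2-[2-(allyloxy)-5-methoxy-4-methylphenyl]oxiran-2-yl}methanol, 12 tigloyl chloride [(E)-2-methylbut-2-enoyl chloride]
Product: 13 {(2R)-2-[2-(allyloxy)-5-methoxy-4-methylphenyl]oxiran-2-yl}methyl (E)-2-methylbut-2-enoate
Conditions: 12, Et3N, DMAP (cat.), CH2Cl2, 0 °C
Reagents that add atoms: none
Why: DMAP-catalysed O-acylation of the primary alcohol with the thermodynamically stable (E)-acyl chloride under basic conditions that the acid-labile benzylic epoxide should tolerate (the descriptor changes from S to R only through CIP priorities).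

**Step 7**
Reactants: 13 {(2R)-2-[2-(allyloxy)-5-methoxy-4-methylphenyl]oxiran-2-yl}methyl (E)-2-methylbut-2-enoate
Product: 14 [(2R)-2-(2-hydroxy-5-methoxy-4-methylphenyl)oxiran-2-yl]methyl (E)-2-methylbut-2-enoate
Conditions: Pd(PPh3)4 (5 mol%), morpholine, THF, 0 °C to rt; short silica plug, used at once
Reagents that add atoms: none
Why: Tsuji–Trost deallylation, in which Pd(0) ionises the aryl allyl ether to a π-allyl complex that morpholine captures; the conditions are neutral and non-reductive, so epoxide and tiglate should survive.

**Step 8**
Reactants: 14 [(2R)-2-(2-hydroxy-5-methoxy-4-methylphenyl)oxiran-2-yl]methyl (E)-2-methylbut-2-enoate, 15 angelic anhydride [(Z)-2-methylbut-2-enoic anhydride]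
Product: 16 2-[(2R)-2-({[(E)-2-methylbut-2-enoyl]oxy}methyl)oxiran-2-yl]-4-methoxy-5-methylphenyl (Z)-2-methylbut-2-enoate (target)
Conditions: 15, Et3N, CH2Cl2, 0 °C to rt (no DMAP)
Reagents that add atoms: none
Why: Amine-mediated O-acylation of the phenol by the anhydride (stereoconservative angeloylation); without a nucleophilic catalyst or heat, the (Z)-enoate should not isomerise to the tiglate.

**Compound list**
1 | 4-methoxy-3-methylphenol | COc1ccc(O)cc1C | starting material
2 | 2-bromo-4-methoxy-5-methylphenol | Oc1cc(C)c(OC)cc1Br | intermediate
3 | 1-(allyloxy)-2-bromo-4-methoxy-5-methylbenzene | C=CCOc1cc(C)c(OC)cc1Br | intermediate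
4 | oxetan-3-one | O=C1COC1 | starting material
5 | [2-(allyloxy)-5-methoxy-4-methylphenyl]lithium | C=CCOc1cc(C)c(OC)cc1[Li] | intermediate (not isolated)
6 | lithium 3-[2-(allyloxy)-5-methoxy-4-methylphenyl]oxetan-3-olate | C=CCOc1cc(C)c(OC)cc1C1(O[Li])COC1 | intermediate (not isolated)
7 | 3-[2-(allyloxy)-5-methoxy-4-methylphenyl]-3-(trimethylsilyloxy)oxetane | C=CCOc1cc(C)c(OC)cc1C1(O[Si](C)(C)C)COC1 | intermediate
8 | 3-[2-(allyloxy)-5-methoxy-4-methylphenyl]-1-(trimethylsilyl)-3-(trimethylsilyloxy)oxetan-1-ium bromide (catalyst-bound ion pair) | C=CCOc1cc(C)c(OC)cc1C1(O[Si](C)(C)C)C[O+]([Si](C)(C)C)C1.[Br-] | intermediate (not isolated)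
9 | (S)-3-bromo-2-[2-(allyloxy)-5-methoxy-4-methylphenyl]-1,2-bis(trimethylsilyloxy)propane | C=CCOc1cc(C)c(OC)cc1[C@](O[Si](C)(C)C)(CO[Si](C)(C)C)CBr | intermediate
10 | (S)-3-bromo-2-[2-(allyloxy)-5-methoxy-4-methylphenyl]propane-1,2-diol | C=CCOc1cc(C)c(OC)cc1[C@](O)(CO)CBr | intermediate (not isolated)
11 | {(2S)-2-[2-(allyloxy)-5-methoxy-4-methylphenyl]oxiran-2-yl}methanol | C=CCOc1cc(C)c(OC)cc1[C@]1(CO)CO1 | intermediate
12 | tigloyl chloride, (E)-2-methylbut-2-enoyl chloride | C/C=C(\C)C(=O)Cl | starting material
13 | {(2R)-2-[2-(allyloxy)-5-methoxy-4-methylphenyl]oxiran-2-yl}methyl (E)-2-methylbut-2-enoate | C=CCOc1cc(C)c(OC)cc1[C@]1(COC(=O)/C(C)=C/C)CO1 | intermediate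
14 | [(2R)-2-(2-hydroxy-5-methoxy-4-methylphenyl)oxiran-2-yl]methyl (E)-2-methylbut-2-enoate | Oc1cc(C)c(OC)cc1[C@]1(COC(=O)/C(C)=C/C)CO1 | intermediate
15 | angelic anhydride, (Z)-2-methylbut-2-enoic anhydride | C/C=C(/C)C(=O)OC(=O)/C(C)=C\C | starting material
16 | 2-[(2R)-2-({[(E)-2-methylbut-2-enoyl]oxy}methyl)oxiran-2-yl]-4-methoxy-5-methylphenyl (Z)-2-methylbut-2-enoate | C/C=C(/C)C(=O)Oc1cc(C)c(OC)cc1[C@]1(COC(=O)/C(C)=C/C)CO1 | target

**Total step count:** 8. **Longest linear sequence:** 8 steps (from 1).

**Steps most likely to fail**

1. Step 4. The catalyst may not discriminate the two enantiotopic CH2 groups well enough when C3 carries both an aryl and a silyloxy group. The electron-rich benzylic C3–O bond may ionise instead of the CH2 being opened. The ortho allyloxy oxygen may also take part as an internal nucleophile, with loss of the allyl group. The fallback sets out from 3 and returns at 11, replacing group selection by face-selective oxidation. Compound 3 is converted with Mg in THF into [2-(allyloxy)-5-methoxy-4-methylphenyl]magnesium bromide F1. CuI-catalysed carbomagnesiation of propargyl alcohol (pre-deprotonated with i-PrMgCl) by F1 should give 2-[2-(allyloxy)-5-methoxy-4-methylphenyl]prop-2-en-1-ol F2. Sharpless asymmetric epoxidation of F2 [Ti(Oi-Pr)4, L-(+)-diethyl tartrate, t-BuOOH, 4 Å MS, CH2Cl2, −20 °C] should deliver oxygen to the face that leads to the (S)-glycidol 11. The route then resumes at step 6.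

2. Step 7. Once the ortho hydroxyl is free, the phenol or phenoxide may open the neighbouring tertiary benzylic oxirane (quinone-methide-type ring opening or closure to a dihydrobenzofuran) during reaction, work-up or storage. The fallback sets out from 13 and returns at 16 without ever releasing the free phenol. Pd(PPh3)4-catalysed hydrostannolysis of the allyl ether with Bu3SnH (slow addition, CH2Cl2, rt) is run in the presence of angelic anhydride 15. The covalent, weakly basic tributyl{2-[(2R)-2-({[(E)-2-methylbut-2-enoyl]oxy}methyl)oxiran-2-yl]-4-methoxy-5-methylphenoxy}stannane F3 should be acylated in the flask by 15 to give 16 directly. The hindered trisubstituted enoates are expected to resist Pd/tin hydride conjugate reduction.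

3. Step 8. The angeloyl unit may isomerise from Z to E during acyl transfer (reversible conjugate addition of base or nucleophile to the acyl donor), or acylation of the hindered phenol may be slow enough for the epoxide to suffer. The fallback sets out from 14 and returns at 16, forming the Z double bond after the ester bond. DCC-mediated esterification of 14 with 2-[bis(2,2,2-trifluoroethoxy)phosphoryl]propanoic acid should give 2-[(2R)-2-({[(E)-2-methylbut-2-enoyl]oxy}methyl)oxiran-2-yl]-4-methoxy-5-methylphenyl 2-[bis(2,2,2-trifluoroethoxy)phosphoryl]propanoate F4 (mixture of epimers at the phosphonate carbon). Still–Gennari olefination of F4 with acetaldehyde (KHMDS, 18-crown-6, THF, −78 °C) should then give 16 with kinetic Z selectivity.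

**Further compounds**
F1 | step 4 | [2-(allyloxy)-5-methoxy-4-methylphenyl]magnesium bromide | C=CCOc1cc(C)c(OC)cc1[Mg]Br
F2 | step 4 | 2-[2-(allyloxy)-5-methoxy-4-methylphenyl]prop-2-en-1-ol | C=CCOc1cc(C)c(OC)cc1C(=C)CO
F3 | step 7 | tributyl{2-[(2R)-2-({[(E)-2-methylbut-2-enoyl]oxy}methyl)oxiran-2-yl]-4-methoxy-5-methylphenoxy}stannane | CCCC[Sn](CCCC)(CCCC)Oc1cc(C)c(OC)cc1[C@]1(COC(=O)/C(C)=C/C)CO1
F4 | step 8 | 2-[(2R)-2-({[(E)-2-methylbut-2-enoyl]oxy}methyl)oxiran-2-yl]-4-methoxy-5-methylphenyl 2-[bis(2,2,2-trifluoroethoxy)phosphoryl]propanoate | CC(C(=O)Oc1cc(C)c(OC)cc1[C@]1(COC(=O)/C(C)=C/C)CO1)P(=O)(OCC(F)(F)F)OCC(F)(F)F
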